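The benzil is cut between the anisyl ipso carbon and the neighbouring diketone carbon. This carbon is α to the ketone on C6 of the chromene, so at the methyl ketone oxidation level it is an enolisable CH3 next to the hydrogen-bonded C5 phenol. The key step is a one-pot palladium-catalysed α-arylation of 6-acetyl-5-hydroxy-8-methoxy-2,2-dimethyl-2H-chromene with 4-bromoanisole, followed in the same flask by aerobic oxidation of the doubly activated CH2 of the deoxybenzoin to the second carbonyl. The precursor, an acetylchromene, comes in two protecting-group-free steps from 4-methoxyresorcinol: C-acetylation and chromene annulation with prenal at the carbon between the two hydroxyls.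

Key step: step 3

Remark: 4-methoxyresorcinol is taken as a catalogue compound. The target has no stereocentre, and its only stereo-element, the cis C3=C4 double bond, is fixed by the pyran ring.

Step 1
Reactants: 1 4-methoxybenzene-1,3-diol (4-methoxyresorcinol)
Product: 2 1-(2,4-dihydroxy-5-methoxyphenyl)ethan-1-one
Conditions: AcOH, ZnCl2, 140 °C
Reagents that add atoms: acetic acid, CC(=O)O
Why: Nencki-type Friedel–Crafts C-acylation should occur at C6, the unhindered position ortho to one hydroxyl and para to the other (C2 lies between two hydroxyls and C5 is meta to both), and the hydrogen-bonded o-hydroxy ketone formed is deactivated towards a second acylation.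

Step 2
Reactants: 2 1-(2,4-dihydroxy-5-methoxyphenyl)ethan-1-one, 3 3-methylbut-2-enal (prenal)
Product: 4 1-(5-hydroxy-8-methoxy-2,2-dimethyl-2H-chromen-6-yl)ethan-1-one
Conditions: EDDA (10 mol%), xylene, 140 °C
Reagents that add atoms: none
Why: Amine-catalysed Knoevenagel-type condensation of prenal at C3, the only ring carbon activated by both hydroxyls, should give an ortho-quinone methide that closes by oxa-6π electrocyclisation onto the free C4 oxygen and not onto the C2 hydroxyl that is hydrogen-bonded to the acetyl group, as is known for resacetophenone.

Step 3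
Reactants: 4 1-(5-hydroxy-8-methoxy-2,2-dimethyl-2H-chromen-6-yl)ethan-1-one, 5 1-bromo-4-methoxybenzene (4-bromoanisole)
Product: 7 Dielsianone, via deoxybenzoin 6 (not isolated)
Conditions: Pd2(dba)3 (2 mol%), XPhos (5 mol%), NaOtBu (3 equiv), toluene, 80 °C; then AcOH (1 equiv), DABCO, DMF, air, 90 °C
Reagents that add atoms: dioxygen (air), O=O
Why: NaOtBu turns 4 into its phenoxide–enolate, 4-bromoanisole adds oxidatively to Pd(0)/XPhos, and the arylpalladium enolate reductively eliminates to form the anisyl–CH2 bond of deoxybenzoin 6; after buffering with AcOH, DABCO-mediated enolisation of the doubly activated CH2 and capture by O2 should give an α-hydroperoxide that loses water (Kornblum–DeLaMare type) to the 1,2-dione. The closest known reaction types are the palladium-catalysed α-arylation of aryl methyl ketones with aryl bromides and the base-mediated aerobic oxidation of deoxybenzoins to benzils, here telescoped. No ring is closed and no stereocentre is formed. The step needs mono- over diarylation, secured by the bulky ligand, the more hindered secondary enolate of 6 and a small excess of 4, and C- over O-arylation, secured because the C5 phenoxide is di-ortho-substituted and chelated to the ketone. The phenoxide also deactivates the ketone against aldol self-condensation, the cis-disubstituted chromene alkene is a poor Heck acceptor, and the weak amine base used in the oxidation should prevent cleavage of the dione.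

Compound list
1 | 4-methoxybenzene-1,3-diol (4-methoxyresorcinol) | COc1ccc(O)cc1O | starting material
2 | 1-(2,4-dihydroxy-5-methoxyphenyl)ethan-1-one | CC(=O)c1cc(OC)c(O)cc1O | intermediate
3 | 3-methylbut-2-enal (prenal) | CC(C)=CC=O | starting material
4 | 1-(5-hydroxy-8-methoxy-2,2-dimethyl-2H-chromen-6-yl)ethan-1-one | CC(=O)c1cc(OC)c2c(c1O)C=CC(C)(C)O2 | intermediate
5 | 1-bromo-4-methoxybenzene (4-bromoanisole) | COc1ccc(Br)cc1 | starting material
6 | 1-(5-hydroxy-8-methoxy-2,2-dimethyl-2H-chromen-6-yl)-2-(4-methoxyphenyl)ethan-1-one (deoxybenzoin, not isolated) | COc1ccc(CC(=O)c2cc(OC)c3c(c2O)C=CC(C)(C)O3)cc1 | intermediate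
7 | Dielsianone, 1-(5-hydroxy-8-methoxy-2,2-dimethyl-2H-chromen-6-yl)-2-(4-methoxyphenyl)ethane-1,2-dione | COc1ccc(C(=O)C(=O)c2cc(OC)c3c(c2O)C=CC(C)(C)O3)cc1 | target

Total step count: 3. Longest linear sequence: 3 steps (1 → 2 → 4 → 7).

Steps most likely to fail

Step 3 (key step). Chelation of palladium by the o-phenoxide ketone and slow enolisation of the phenoxide-bearing ketone may stall the arylation. Oxidative degradation of the electron-rich phenoxide ring or cleavage of the dione may also occur during aeration. The fallback sets out from 4 and comes back at 7. Riley oxidation of the acetyl group (SeO2, dioxane/H2O, 90 °C) should give the arylglyoxal 2-(5-hydroxy-8-methoxy-2,2-dimethyl-2H-chromen-6-yl)-2-oxoacetaldehyde F1, handled as its hydrate. Rhodium-catalysed 1,2-addition of 4-methoxyphenylboronic acid ([Rh(cod)OH]2, dioxane/H2O, 60 °C) should form the same aryl–carbon bond chemoselectively at the aldehyde and give the racemic benzoin 2-hydroxy-1-(5-hydroxy-8-methoxy-2,2-dimethyl-2H-chromen-6-yl)-2-(4-methoxyphenyl)ethan-1-one F2. Oxidation of its secondary alcohol (MnO2, CH2Cl2, rt) should then give 7.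

Step 2. Competing ring closure onto the hydrogen-bonded oxygen, aldol condensation of the acetyl group with prenal, or oligomerisation of prenal may lower the conversion to the chromene. The fallback sets out from 2 and comes back at 4. Alkylation of the free C4 hydroxyl with 3-chloro-3-methylbut-1-yne (DBU, CuCl2 cat., MeCN, 0 °C) should give the aryl propargyl ether 1-[2-hydroxy-5-methoxy-4-(2-methylbut-3-yn-2-yloxy)phenyl]ethan-1-one F3. Heating in N,N-diethylaniline at 190 °C should give 4 by propargyl Claisen rearrangement to C3 (the only free ortho position), 1,5-hydrogen shift and oxa-6π electrocyclisation.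

Step 1. Cleavage of the methyl ether, O-acetylation or a second acylation may occur at 140 °C in the presence of zinc chloride. The fallback sets out from 1 and comes back at 2. Hoesch reaction with acetonitrile (ZnCl2, HCl gas, Et2O, 0 °C) should precipitate the ketiminium salt 1-(2,4-dihydroxy-5-methoxyphenyl)ethan-1-iminium chloride F4, formed at the same C6 position under mild conditions. Hydrolysis in water at 100 °C should give 2.

Further compounds
F1 | step 3 | 2-(5-hydroxy-8-methoxy-2,2-dimethyl-2H-chromen-6-yl)-2-oxoacetaldehyde | O=CC(=O)c1cc(OC)c2c(c1O)C=CC(C)(C)O2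
F2 | step 3 | 2-hydroxy-1-(5-hydroxy-8-methoxy-2,2-dimethyl-2H-chromen-6-yl)-2-(4-methoxyphenyl)ethan-1-one (racemic) | COc1ccc(C(O)C(=O)c2cc(OC)c3c(c2O)C=CC(C)(C)O3)cc1
F3 | step 2 | 1-[2-hydroxy-5-methoxy-4-(2-methylbut-3-yn-2-yloxy)phenyl]ethan-1-one | CC(=O)c1cc(OC)c(OC(C)(C)C#C)cc1O
F4 | step 1 | 1-(2,4-dihydroxy-5-methoxyphenyl)ethan-1-iminium chloride | CC(=[NH2+])c1cc(OC)c(O)cc1O.[Cl-]
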